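The earlier runs and the new flask were computed with constants of no real substance, and the scatter is random.

One percent on these readings means one hundredth of both substrates together as charged, so the left-handed substrate starts at 50.0%. A single-handed reagent goes into this racemate, and you want the left-handed product in each flask.

| setting | summer | dawn | zeta | delta | gamma | alpha | beta |
|---|---|---|---|---|---|---|---|
| left-handed substrate | 0.086 M | 0.086 M | 0.086 M | 0.086 M | 0.086 M | 0.086 M | 0.086 M |
| right-handed substrate | 0.086 M | 0.086 M | 0.086 M | 0.086 M | 0.086 M | 0.086 M | 0.086 M |
| reagent | 0.093 M | 1.2 M | 0.120 M | 0.0800 M | 1.00 M | 0.258 M | 0.150 M |
| remark | run made earlier | run made earlier |  |  |  |  |  |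
| time |  |  | 30 min | 30 min | 30 min | 30 min | 30 min |

- summer (time / min: left-handed product / %, left-handed substrate / %): 0.833: 1.6, 47.7; 2.50: 4.9, 45.0; 4.00: 6.2, 43.3; 6.00: 7.6, 41.6; 10.0: 11.0, 38.7; 12.0: 12.5, 38.1; 15.0: 13.8, 35.5
- dawn (time / min: left-handed product / %, left-handed substrate / %): 0.833: 19.2, 29.8; 2.50: 31.7, 15.8; 4.00: 37.0, 11.5; 6.00: 41.6, 7.2; 10.0: 46.2, 3.2; 12.0: 47.0, 1.9; 15.0: 48.7, 1.0

(each reading ± 0.3 percentage points)

1. all flasks from highest to lowest amount of left-handed product, in percent of the left-handed substrate and right-handed substrate together charged, at 30 min (zeta / delta / gamma / alpha / beta)
2. the amount of left-handed product, in percent of the left-handed substrate and right-handed substrate together charged of the flask you put first, at 30 min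
3. the amount of left-handed product, in percent of the left-handed substrate and right-handed substrate together charged of the flask you put last, at 30 min

- reagent is single-handed; left-handed substrate and right-handed substrate are mirror images of each other, charged as a racemate, each of them at the stated concentration
- reactions considered so far: reagent + left-handed substrate -> left-handed product; reagent + right-handed substrate -> right-handed product; left-handed substrate <-> right-handed substrate; left-handed product <-> right-handed product
- the handed part of reagent does not stay in what it makes, so the products of the two hands are mirror images too

The dawn run looks contradictory. Its c_reagent stands far above c_left-handed substrate, yet the readings of the left-handed substrate give a first fall of 0.621 min⁻¹ and a later one of 0.213 min⁻¹, which is slower. Even taking both substrates whole, the dawn reagent loses 14.3% of its charge, less than the 65.7% lost from that rate, so I take it that the left-handed substrate is refilled from the right-handed substrate. But left-handed substrate plus left-handed product still reads 49.7% at the last dawn reading. I therefore take it that what arrives from the right leaves again, as left-handed product turning into right-handed product.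

So the reagent pays for both products, and if the hands mix quickly, the two products grow nearly alike: two parts of reagent go for each part of left-handed product. In delta, reagent is the limiting reagent, and half of its charge, in percent of both substrates, is 23.3%. Call this the reagent ceiling. The share of reagent left is then one minus left-handed product over ceiling.

The forecast gives gamma > alpha > beta > zeta > delta, with 49.4% first and 19.5% last, and it holds that “neither racemisation is visible”. My grounds differ from that, but its delta value lies under my ceiling.

The flasks give gamma > alpha > beta > zeta > delta, with 49.8% first and 16.8% last.

    reagent + left-handed substrate → left-handed product (k = 0.0100 M⁻¹ s⁻¹)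
    reagent + right-handed substrate → right-handed product (k = 3.50 × 10⁻⁴ M⁻¹ s⁻¹)
    left-handed substrate ⇌ right-handed substrate (k = 0.00540 s⁻¹)
    left-handed product ⇌ right-handed product (k = 0.00760 s⁻¹)

Delta's 16.8% against its ceiling of 23.3% reckons to 27.9% of the reagent left, and the flask holds 28.8%. After 300 min delta holds 23.3% of left-handed product, with 0.0104% of its reagent remaining. Now take the same flask with 0.032 M of reagent. You reckon its ceiling as 9.30%, and at 30 min it holds 7.23% of left-handed product. That reckons to 22.3% of the reagent left, and the flask holds 23%.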